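## Retrosynthetic overview

1. Target 16 ← desilylation of 15 ← acetylation of diol 14 ← one Luche reduction of diketone 13 (sets C2 and C9) ← isovaleroylation of ketol 12.
2. 12 ← axial isopropenyl cuprate addition (sets C7) to ring B enone 11 ← MnO2 oxidation of the allylic C9 alcohol of 10.
3. Ring A enone 10 (C15 now in place) ← Stork–Danheiser methyl addition and transposition on 8 ← 9-OH-directed reduction (sets C1) of trans-enedione 6.
4. 6 ← silylation and C5 epimerization of cis adduct 4 ← catalytic enantioselective endo Diels–Alder (sets C10 and C9) of quinone 2 (ring A, present first) with diene 3 (forms ring B).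
5. 2 ← Teuber oxidation of achiral 2-hydroxy-3-methoxybenzyl alcohol 1.

Convention: names use eudesmane numbering (ring A = C1–C5, C10; ring B = C5–C10; C14 on C10, C15 on C4); the decalin is viewed with ring A on the left and C10 at the top of the ring fusion, α = below, β = above (C14 is α).

Assumption: TRIP, 3,3'-bis(2,4,6-triisopropylphenyl)-1,1'-binaphthyl-2,2'-diyl hydrogen phosphate, is used as the enantiomer that delivers 4 as drawn below.

## Route

Step 1
Reactants: 1 2-hydroxy-3-methoxybenzyl alcohol
Product: 2 2-(hydroxymethyl)-6-methoxy-1,4-benzoquinone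
Conditions: (KSO3)2NO (2.2 equiv), KH2PO4, H2O–acetone, 0 °C → rt
Reagents that add atoms: potassium nitrosodisulfonate (Fremy's salt), [K+].[K+].[O]N(S(=O)(=O)[O-])S(=O)(=O)[O-]
Why: Teuber oxidation: the nitrosodisulfonate radical converts a phenol with a free para position into the p-quinone and leaves the benzylic alcohol alone; no stereocenter is formed.

Step 2
Reactants: 2 2-(hydroxymethyl)-6-methoxy-1,4-benzoquinone; 3 (E)-1-(trimethylsilyloxy)buta-1,3-diene
Product: 4 cis-fused adduct 8a-(hydroxymethyl)-2-methoxy-8-(trimethylsilyloxy)-4a,5,8,8a-tetrahydronaphthalene-1,4-dione (5α-H; 9β-OTMS; 10α-CH2OH)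
Conditions: TRIP (10 mol %, the enantiomer that gives the drawn configuration), 4 Å MS, toluene, −60 °C
Reagents that add atoms: none
Why: Proposed new method: the BINOL-phosphoric acid is expected to hold 2 by two hydrogen bonds (P=O to the CH2O–H, P–OH to the neighbouring C1 carbonyl), which activates C1=O so that C5 is the electrophilic terminus as in the thermal reaction (the methoxy group switches off the C2=C3 bond), and endo [4+2] addition of the E-diene on the open face then joins C6 to C5 and C9 to C10 and sets C10, C9 (oxygen trans to C14) and the cis C5–H in one step; the closest known reaction types are Brønsted-acid-catalysed Diels–Alder and vinylogous Mukaiyama additions of silyloxydienes and hydroxyl-anchored two-point binding to chiral phosphoric acids, not yet shown for a quinone dienophile.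

Step 3
Reactants: 4 cis-fused adduct
Product: 6 trans-fused bis-silyl ether (5β-H; 9β-OTMS; 14-OTBS; 2-methoxy-2,7-diene-1,4-dione), via cis-fused bis-silyl ether 5 (not isolated)
Conditions: TBSCl, imidazole, CH2Cl2, 0 °C; then DBU (2 equiv), rt
Reagents that add atoms: tert-butyldimethylsilyl chloride (TBSCl), C[Si](C)(Cl)C(C)(C)C
Why: Silylation of the only hydroxyl (mild imidazole conditions avoid retro-aldol loss of formaldehyde) is followed by DBU enolization of the C4 ketone and thermodynamic reprotonation at C5, which gives the trans-fused decalin preferred by angularly substituted decalin-4-ones and sets C5 as 5β-H (base-mediated epimerization).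

Step 4
Reactants: 6 trans-fused bis-silyl ether
Product: 8 1α,9β-diol (14-OTBS; 2-methoxy-2,7-dien-4-one; 5β-H), via 9β-hydroxy enedione 7 (not isolated)
Conditions: AcOH–MeCN (1:1), H2O (2 equiv), 0 °C; then Me4NBH(OAc)3, −30 → −10 °C
Reagents that add atoms: none
Why: Evans–Saksena hydroxyl-directed reduction: the acid first cleaves the labile TMS ether, the axial 9β-OH then binds boron and delivers hydride intramolecularly to the β face of the C1 ketone (anti-1,3-diol), so C1 becomes 1α-OH while the vinylogous ester carbonyl C4 is not reduced.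

Step 5
Reactants: 8 1α,9β-diol
Product: 10 1α,9β-dihydroxy-4-methyl-3,7-dien-2-one (14-OTBS; 5β-H), via tertiary C4 carbinol 9 (not isolated)
Conditions: MeLi (4 equiv), CeCl3, THF, −78 °C; then 1 M HCl, THF, 0 °C
Reagents that add atoms: methyllithium, [Li]C; water, O
Why: Stork–Danheiser sequence: the organocerium reagent adds 1,2 to the vinylogous ester carbonyl C4 without enolizing it (this brings in C15), and aqueous acid then hydrolyses the enol ether and expels the tertiary hydroxyl to give the transposed 4-methyl-3-en-2-one; the transient C4 centre disappears and no other stereocenter is touched.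

Step 6
Reactants: 10 1α,9β-dihydroxy-4-methyl-3,7-dien-2-one
Product: 11 1α-hydroxy-4-methyl-3,7-diene-2,9-dione (14-OTBS; 5β-H)
Conditions: MnO2 (excess), CH2Cl2, rt
Reagents that add atoms: none
Why: Selective allylic oxidation: MnO2 oxidizes only the allylic C9 alcohol to the ring B enone because the C1 hydroxyl is no longer allylic once C2 is a ketone; C9 is set again in step 9.

Step 7
Reactants: 11 1α-hydroxy-4-methyl-3,7-diene-2,9-dione
Product: 12 1α-hydroxy-7β-isopropenyl-4-methyl-3-ene-2,9-dione (14-OTBS; 5β-H)
Conditions: CH2=C(CH3)MgBr (4.4 equiv), CuBr·SMe2 (2.2 equiv), THF, −78 °C; aq. NH4Cl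
Reagents that add atoms: isopropenylmagnesium bromide, C=C(C)[Mg]Br
Why: Cuprate conjugate addition: the ring B enone has an unsubstituted β-carbon and takes the isopropenyl group by stereoelectronically favoured axial attack on the β face of the rigid trans-decalin (chair-like enolate, only H5 syn-axial), which sets C7 as 7β, while the β,β-disubstituted ring A enone is inert and the excess reagent covers the free hydroxyl.

Step 8
Reactants: 12 1α-hydroxy-7β-isopropenyl-4-methyl-3-ene-2,9-dione
Product: 13 1α-(3-methylbutanoyloxy)-7β-isopropenyl-4-methyl-3-ene-2,9-dione (14-OTBS)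
Conditions: (CH3)2CHCH2COCl, pyridine, DMAP (cat.), CH2Cl2, 0 °C
Reagents that add atoms: 3-methylbutanoyl chloride (isovaleryl chloride), CC(C)CC(Cl)=O
Why: DMAP-catalysed esterification of the only free hydroxyl places the isovalerate on O1; no stereocenter changes.

Step 9
Reactants: 13 1α-isovalerate diketone
Product: 14 2α,9β-diol 1α-isovalerate (14-OTBS)
Conditions: NaBH4, CeCl3·7H2O, MeOH, −78 → −40 °C; AcOH quench
Reagents that add atoms: none
Why: Luche reduction: hydride reaches C2 from the β face because the axial C14 group screens the α face (gives 2α-OH) and reaches C9 from the α face because the axial 7β-isopropenyl group blocks the β face (gives axial 9β-OH), while the cerium salt and low temperature suppress conjugate reduction, ester cleavage and acyl migration.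

Step 10
Reactants: 14 2α,9β-diol 1α-isovalerate
Product: 15 2α,9β-diacetate 1α-isovalerate (14-OTBS)
Conditions: Ac2O, DMAP, pyridine, CH2Cl2, rt → 40 °C
Reagents that add atoms: acetic anhydride, CC(=O)OC(C)=O
Why: DMAP-catalysed acetylation esterifies both secondary alcohols at once while the primary oxygen is still silylated; no stereocenter changes.

Step 11
Reactants: 15 2α,9β-diacetate 1α-isovalerate
Product: 16 target CNP0257109.1
Conditions: HF·pyridine, pyridine, THF, 0 °C → rt
Reagents that add atoms: none
Why: Fluoride-mediated desilylation under mildly acidic conditions frees the primary C14 hydroxyl without ester cleavage or acyl migration and gives the target.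

## Compound list

1 | 2-hydroxy-3-methoxybenzyl alcohol (o-vanillyl alcohol) | COc1cccc(CO)c1O | starting material
2 | 2-(hydroxymethyl)-6-methoxy-1,4-benzoquinone | COC1=CC(=O)C=C(CO)C1=O | intermediate
3 | (E)-1-(trimethylsilyloxy)buta-1,3-diene | C=C/C=C/O[Si](C)(C)C | starting material
4 | cis-fused Diels–Alder adduct, 8a-(hydroxymethyl)-2-methoxy-8-(trimethylsilyloxy)-4a,5,8,8a-tetrahydronaphthalene-1,4-dione (5α-H, 9β-OTMS, 10α-CH2OH) | C1=C[C@H](O[Si](C)(C)C)[C@@]2(CO)[C@@H](C1)C(=O)C=C(OC)C2=O | intermediate
5 | cis-fused bis-silyl ether (as 4 with 14-OTBS; 5α-H) | C1=C[C@H](O[Si](C)(C)C)[C@@]2(CO[Si](C)(C)C(C)(C)C)[C@@H](C1)C(=O)C=C(OC)C2=O | intermediate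
6 | trans-fused bis-silyl ether (5β-H, 9β-OTMS, 14-OTBS, 2-methoxy-2,7-diene-1,4-dione) | C1=C[C@H](O[Si](C)(C)C)[C@@]2(CO[Si](C)(C)C(C)(C)C)[C@H](C1)C(=O)C=C(OC)C2=O | intermediate
7 | 9β-hydroxy trans-enedione (14-OTBS, 2-methoxy-2,7-diene-1,4-dione) | C1=C[C@H](O)[C@@]2(CO[Si](C)(C)C(C)(C)C)[C@H](C1)C(=O)C=C(OC)C2=O | intermediate
8 | 1α,9β-dihydroxy-2-methoxy-2,7-dien-4-one (14-OTBS, 5β-H) | C1=C[C@H](O)[C@@]2(CO[Si](C)(C)C(C)(C)C)[C@H](C1)C(=O)C=C(OC)[C@@H]2O | intermediate
9 | 1α,4α,9β-trihydroxy-2-methoxy-4β-methyl-2,7-diene (14-OTBS; C4 configuration predicted, inconsequential) | C1=C[C@H](O)[C@@]2(CO[Si](C)(C)C(C)(C)C)[C@H](C1)[C@](C)(O)C=C(OC)[C@@H]2O | intermediate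
10 | 1α,9β-dihydroxy-4-methyl-3,7-dien-2-one (14-OTBS, 5β-H) | C1=C[C@H](O)[C@@]2(CO[Si](C)(C)C(C)(C)C)[C@H](C1)C(C)=CC(=O)[C@@H]2O | intermediate
11 | 1α-hydroxy-4-methyl-3,7-diene-2,9-dione (14-OTBS, 5β-H) | C1=CC(=O)[C@@]2(CO[Si](C)(C)C(C)(C)C)[C@H](C1)C(C)=CC(=O)[C@@H]2O | intermediate
12 | 1α-hydroxy-7β-isopropenyl-4-methyl-3-ene-2,9-dione (14-OTBS, 5β-H) | C=C(C)[C@@H]1CC(=O)[C@@]2(CO[Si](C)(C)C(C)(C)C)[C@H](C1)C(C)=CC(=O)[C@@H]2O | intermediate
13 | 1α-(3-methylbutanoyloxy)-7β-isopropenyl-4-methyl-3-ene-2,9-dione (14-OTBS) | C=C(C)[C@@H]1CC(=O)[C@@]2(CO[Si](C)(C)C(C)(C)C)[C@H](C1)C(C)=CC(=O)[C@@H]2OC(=O)CC(C)C | intermediate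
14 | 2α,9β-dihydroxy-1α-(3-methylbutanoyloxy)-14-(tert-butyldimethylsilyloxy)eudesma-3,11-diene (5β-H, 7β-isopropenyl) | C=C(C)[C@@H]1C[C@H](O)[C@@]2(CO[Si](C)(C)C(C)(C)C)[C@H](C1)C(C)=C[C@H](O)[C@@H]2OC(=O)CC(C)C | intermediate
15 | 2α,9β-diacetoxy-1α-(3-methylbutanoyloxy)-14-(tert-butyldimethylsilyloxy)eudesma-3,11-diene | C=C(C)[C@@H]1C[C@H](OC(C)=O)[C@@]2(CO[Si](C)(C)C(C)(C)C)[C@H](C1)C(C)=C[C@H](OC(C)=O)[C@@H]2OC(=O)CC(C)C | intermediate
16 | CNP0257109.1, (1R,2S,5R,7S,9S,10S)-2,9-diacetoxy-14-hydroxy-1-(3-methylbutanoyloxy)eudesma-3,11-diene (1α-O-isovaleryl, 2α-OAc, 9β-OAc, 5β-H, 7β-isopropenyl, 10α-CH2OH) | C=C(C)[C@@H]1C[C@H](OC(C)=O)[C@@]2(CO)[C@H](C1)C(C)=C[C@H](OC(C)=O)[C@@H]2OC(=O)CC(C)C | target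

## Step count and risks

Total step count: 11. Longest linear sequence: 11 steps (1 → 16); diene 3 is used as purchased.

Steps most likely to fail:

Step 2 (the proposed new cycloaddition). The risks are low enantioselectivity, a racemic background reaction of the self-activated hydroxymethyl quinone, and silyl transfer from the diene to the free hydroxyl. The fallback uses known chemistry and sets out from compound 1. The benzylic hydroxyl is silylated first (TBSCl, imidazole) to give 2-[(tert-butyldimethylsilyloxy)methyl]-6-methoxyphenol F1. Teuber oxidation with (KSO3)2NO gives 2-[(tert-butyldimethylsilyloxy)methyl]-6-methoxy-1,4-benzoquinone F2. The cycloaddition with 3 is then run as a chelation-controlled Lewis-acid Diels–Alder with the catalyst made from BINOL (enantiomer chosen for the configuration of 5) and TiCl2(OiPr)2 (4 Å MS, toluene, −30 °C). This BINOL–titanium system is an established one for enantioselective additions of oxygenated dienes to 2-methoxy-1,4-benzoquinones; it binds the methoxy oxygen and the C1 carbonyl and so gives the same regiochemistry. The product is 5, and the route is rejoined at compound 5, which is treated with DBU as in step 3.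

Step 7 (cuprate addition to a substrate whose free α-ketol is also a β-hydroxy ketone). The risks are retro-aldol opening of ring A and enolization. The fallback sets out from compound 11. The hydroxyl is acylated first (isovaleryl chloride, pyridine, DMAP) to give 1α-(3-methylbutanoyloxy)-4-methyl-3,7-diene-2,9-dione F3. The isopropenyl group is then introduced under neutral conditions by the known rhodium-catalysed 1,4-addition of an alkenylboron reagent to a cyclic enone (isopropenylboronic acid pinacol ester, [Rh(cod)OH]2, dioxane–H2O, 40 °C). This tolerates the ester, avoids the electron-transfer cleavage of α-acyloxy ketones that cuprates can cause, and should add to the same less hindered axial trajectory. The product is 13, and the route is rejoined at compound 13.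

Step 9 (two ketones reduced in one operation). The risks are the wrong face at C9 and migration of the isovalerate to O2. The fallback sets out from compound 12, before acylation. The free 1α-hydroxyl directs an Evans–Saksena reduction (Me4NBH(OAc)3, AcOH–MeCN, −30 °C) of the saturated C9 ketone by intramolecular hydride delivery, giving the anti 1α,9β-dihydroxy-7β-isopropenyl-4-methyl-3-en-2-one F4; the conjugated C2 ketone, which would need a five-membered delivery, is left. The equatorial C1 hydroxyl is then acylated selectively over the hindered axial C9 hydroxyl (isovaleryl chloride, pyridine, −20 °C) to give 9β-hydroxy-1α-(3-methylbutanoyloxy)-7β-isopropenyl-4-methyl-3-en-2-one F5. A Luche reduction of the single remaining C2 enone gives 14, where the route is rejoined.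

Further compounds
F1 | step 2 | 2-[(tert-butyldimethylsilyloxy)methyl]-6-methoxyphenol | COc1cccc(CO[Si](C)(C)C(C)(C)C)c1O
F2 | step 2 | 2-[(tert-butyldimethylsilyloxy)methyl]-6-methoxy-1,4-benzoquinone | COC1=CC(=O)C=C(CO[Si](C)(C)C(C)(C)C)C1=O
F3 | step 7 | 1α-(3-methylbutanoyloxy)-4-methyl-3,7-diene-2,9-dione (14-OTBS, 5β-H) | C1=CC(=O)[C@@]2(CO[Si](C)(C)C(C)(C)C)[C@H](C1)C(C)=CC(=O)[C@@H]2OC(=O)CC(C)C
F4 | step 9 | 1α,9β-dihydroxy-7β-isopropenyl-4-methyl-3-en-2-one (14-OTBS, 5β-H) | C=C(C)[C@@H]1C[C@H](O)[C@@]2(CO[Si](C)(C)C(C)(C)C)[C@H](C1)C(C)=CC(=O)[C@@H]2O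
F5 | step 9 | 9β-hydroxy-1α-(3-methylbutanoyloxy)-7β-isopropenyl-4-methyl-3-en-2-one (14-OTBS, 5β-H) | C=C(C)[C@@H]1C[C@H](O)[C@@]2(CO[Si](C)(C)C(C)(C)C)[C@H](C1)C(C)=CC(=O)[C@@H]2OC(=O)CC(C)C
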